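**Retrosynthetic overview** (target numbering: C1 = quaternary carbinol carrying CH2OBz, C2/C5 = benzoyloxy carbons, C3=C4 alkene, C6 = secondary carbinol)
1. Target ⇐ O2-benzoylation and removal of a 1,6-O-phenylboronate ⇐ allylic alcohol ⇐ Luche reduction of a cyclohex-2-enone (sets C2).
2. Cyclohex-2-enone ⇐ one-carbon ring expansion of a cyclopentanone (diazo C-insertion, 1,2-alkyl shift) with desaturation in the same flask; this key step inserts C3 and creates C3=C4.
3. Cyclopentanone ⇐ anti-selective syn-dihydroxylation (sets C1 and C6) of a 2-(acyloxymethyl)cyclopent-2-enone ⇐ Baylis–Hillman hydroxymethylation of (R)-4-hydroxycyclopentenone, whose stereocentre becomes C5.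
4. Ring order: the five-membered carbocycle is bought; a temporary dioxaborolane forms in step 3; the six-membered carbocycle forms in step 4.

Assumption: 1 and 2 (as formalin) are the purchased starting materials; benzoyl chloride, TMSCHN2 and PhB(OH)2 are used as reagents.

**Step 1**
Reactants: 1 (R)-4-hydroxycyclopent-2-en-1-one; 2 formaldehyde
Product: 3 (4R)-4-hydroxy-2-(hydroxymethyl)cyclopent-2-en-1-one
Conditions: 37% aq. CH2O, imidazole (1 equiv), THF/H2O 1:1, rt
Reagents that add atoms: none
Why: Morita–Baylis–Hillman hydroxymethylation, in which imidazole adds reversibly at C3, the enolate is trapped by formaldehyde at C2 and loss of imidazole restores the enone, so the purchased C4 stereocentre is not touched.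

**Step 2**
Reactants: 3 (4R)-4-hydroxy-2-(hydroxymethyl)cyclopent-2-en-1-one
Product: 4 (4R)-4-(benzoyloxy)-2-[(benzoyloxy)methyl]cyclopent-2-en-1-one
Conditions: BzCl (2.3 equiv), pyridine, CH2Cl2, 0 °C (no DMAP)
Reagents that add atoms: benzoyl chloride O=C(Cl)c1ccccc1
Why: Plain O-acylation of a primary and a secondary allylic alcohol with retention; the short cold reaction without a nucleophilic catalyst avoids SN2′ attack on the Baylis–Hillman ester and β-elimination of the 4-benzoate.

**Step 3**
Reactants: 4 (4R)-4-(benzoyloxy)-2-[(benzoyloxy)methyl]cyclopent-2-en-1-one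
Product: 5 cyclic phenylboronate of (2S,3S,4R)-4-(benzoyloxy)-2-[(benzoyloxy)methyl]-2,3-dihydroxycyclopentan-1-one
Conditions: OsO4 (4 mol %), NMO (1.3 equiv), PhB(OH)2 (1.2 equiv), CH2Cl2, rt
Reagents that add atoms: osmium tetroxide O=[Os](=O)(=O)=O; N-methylmorpholine N-oxide C[N+]1([O-])CCOCC1; phenylboronic acid OB(O)c1ccccc1
Why: Osmium-catalysed syn-dihydroxylation (Upjohn conditions, boronic-acid variant): OsO4 adds to the trisubstituted enone C=C from the face anti to the C4 benzoate, which sets C2 and C3 (future C1 and C6) cis to each other and trans to the benzoate, and PhB(OH)2 cleaves the hindered osmate ester directly to the boronate that masks the α-ketol.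

**Step 4**
Reactants: 5 cyclic phenylboronate of (2S,3S,4R)-4-(benzoyloxy)-2-[(benzoyloxy)methyl]-2,3-dihydroxycyclopentan-1-one
Product: 8 cyclic phenylboronate of (4R,5S,6S)-4-(benzoyloxy)-6-[(benzoyloxy)methyl]-5,6-dihydroxycyclohex-2-en-1-one, via β-ketosilane 6 (not isolated), via enol silane 7 (not isolated)
Conditions: TMSCHN2 (1.3 equiv), Sc(OTf)3 (10 mol %), CH2Cl2, −45 → 0 °C; then IBX·MPO, DMSO, rt
Reagents that add atoms: trimethylsilyldiazomethane C[Si](C)(C)C=[N+]=[N-]
Why: Proposed new method: Sc(OTf)3 activates the ketone for addition of TMSCHN2 and, in the diazonium betaine, the unsubstituted C5 methylene migrates with loss of N2 (1,2-shift) rather than the quaternary C2, whose migration is disfavoured by its α-oxygen and its bulk, so the carbon is inserted only on the CH2 side; the β-ketosilane then undergoes 1,3-Brook shift to the regiodefined enol silane, which blocks a second insertion and is oxidised in the same flask by IBX·MPO to the cyclohex-2-enone with all stereocentres untouched; the closest known reactions are the Lewis-acid-promoted TMSCHN2 ring expansion of cycloalkanones (Tiffeneau–Demjanov-type homologation) and IBX or Saegusa oxidation of silyl enol ethers, which have not been merged into one homologative desaturation or used on polyoxygenated β-acyloxy cyclopentanones.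

**Step 5**
Reactants: 8 cyclic phenylboronate of (4R,5S,6S)-4-(benzoyloxy)-6-[(benzoyloxy)methyl]-5,6-dihydroxycyclohex-2-en-1-one
Product: 9 cyclic 1,6-O-phenylboronate of [(1R,2R,5R,6S)-5-(benzoyloxy)-1,2,6-trihydroxycyclohex-3-en-1-yl]methyl benzoate
Conditions: NaBH4, CeCl3·7H2O, MeOH, −78 °C
Reagents that add atoms: none
Why: Luche 1,2-reduction: the cis-fused boronate holds the quaternary C–O bond pseudo-axial on the lower face, so hydride should add anti to it (Felkin–Anh, convex face) and give the C2 alcohol cis to both boronate oxygens; C1 is unchanged and is R here only by CIP priority.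

**Step 6**
Reactants: 9 cyclic 1,6-O-phenylboronate of [(1R,2R,5R,6S)-5-(benzoyloxy)-1,2,6-trihydroxycyclohex-3-en-1-yl]methyl benzoate
Product: 11 [(1S,2R,5R,6S)-2,5-bis(benzoyloxy)-1,6-dihydroxycyclohex-3-en-1-yl]methyl benzoate, via tribenzoate boronate 10 (not isolated)
Conditions: BzCl, pyridine, DMAP (cat.), CH2Cl2, 0 °C → rt; aqueous wash; then 30% aq. H2O2, EtOAc/acetone, rt
Reagents that add atoms: benzoyl chloride O=C(Cl)c1ccccc1
Why: The only free hydroxyl (allylic C2–OH) is acylated with retention under DMAP catalysis, and the phenylboronate is then removed by neutral oxidative C–B cleavage and borate hydrolysis, which leaves the three benzoates and the alkene intact.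

**Compound list**
1 | (R)-4-hydroxycyclopent-2-en-1-one | O=C1C=C[C@H](O)C1 | starting material
2 | formaldehyde (37% aqueous) | C=O | starting material
3 | (4R)-4-hydroxy-2-(hydroxymethyl)cyclopent-2-en-1-one | O=C1C(CO)=C[C@H](O)C1 | intermediate
4 | (4R)-4-(benzoyloxy)-2-[(benzoyloxy)methyl]cyclopent-2-en-1-one | O=C1C(COC(=O)c2ccccc2)=C[C@H](OC(=O)c2ccccc2)C1 | intermediate
5 | cyclic phenylboronate (2-phenyl-1,3,2-dioxaborolane across O2/O3) of (2S,3S,4R)-4-(benzoyloxy)-2-[(benzoyloxy)methyl]-2,3-dihydroxycyclopentan-1-one; O2 and O3 cis, both trans to the 4-benzoate | O=C1C[C@@H](OC(=O)c2ccccc2)[C@@H]2OB(c3ccccc3)O[C@]12COC(=O)c1ccccc1 | intermediate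
6 | β-ketosilane: (4R,5S,6S)-4-(benzoyloxy)-6-[(benzoyloxy)methyl]-5,6-(phenylboranediyldioxy)-2-(trimethylsilyl)cyclohexan-1-one, both C2 epimers | O=C1C([Si](C)(C)C)C[C@@H](OC(=O)c2ccccc2)[C@@H]2OB(c3ccccc3)O[C@]12COC(=O)c1ccccc1 | intermediate
7 | enol silane: (4R,5S,6S)-4-(benzoyloxy)-6-[(benzoyloxy)methyl]-5,6-(phenylboranediyldioxy)-1-(trimethylsilyloxy)cyclohex-1-ene | C[Si](C)(C)OC1=CC[C@@H](OC(=O)c2ccccc2)[C@@H]2OB(c3ccccc3)O[C@]12COC(=O)c1ccccc1 | intermediate
8 | cyclic phenylboronate (across O5/O6) of (4R,5S,6S)-4-(benzoyloxy)-6-[(benzoyloxy)methyl]-5,6-dihydroxycyclohex-2-en-1-one | O=C1C=C[C@@H](OC(=O)c2ccccc2)[C@@H]2OB(c3ccccc3)O[C@]12COC(=O)c1ccccc1 | intermediate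
9 | cyclic 1,6-O-phenylboronate of [(1R,2R,5R,6S)-5-(benzoyloxy)-1,2,6-trihydroxycyclohex-3-en-1-yl]methyl benzoate; free C2–OH cis to the boronate oxygens, C5–OBz trans to them | O[C@@H]1C=C[C@@H](OC(=O)c2ccccc2)[C@@H]2OB(c3ccccc3)O[C@]12COC(=O)c1ccccc1 | intermediate
10 | cyclic 1,6-O-phenylboronate of [(1S,2R,5R,6S)-2,5-bis(benzoyloxy)-1,6-dihydroxycyclohex-3-en-1-yl]methyl benzoate | O=C(O[C@@H]1C=C[C@@H](OC(=O)c2ccccc2)[C@@H]2OB(c3ccccc3)O[C@]12COC(=O)c1ccccc1)c1ccccc1 | intermediate
11 | [(1S,2R,5R,6S)-2,5-bis(benzoyloxy)-1,6-dihydroxycyclohex-3-en-1-yl]methyl benzoate | O=C(OC[C@@]1(O)[C@H](OC(=O)c2ccccc2)C=C[C@@H](OC(=O)c2ccccc2)[C@@H]1O)c1ccccc1 | target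

**Totals**
Total steps: 6. Longest linear sequence: 6 (fully linear from 1).

**Three steps most likely to fail**

Step 4 (the proposed new step). The C-insertion, the Brook shift and the oxidation must all work in one flask on a hindered β-acyloxy ketone. The fallback uses known chemistry, sets out from 5 and returns at 8. Homologate 5 with TMSCHN2 and BF3·OEt2 (CH2Cl2, −78 → −20 °C) and let the acidic aqueous work-up protodesilylate the β-ketosilane 6. This gives the saturated ring-expanded ketone, the cyclic phenylboronate of (4R,5S,6S)-4-(benzoyloxy)-6-[(benzoyloxy)methyl]-5,6-dihydroxycyclohexan-1-one F1, which is isolated. F1 can enolise only towards C2, so direct ketone dehydrogenation with IBX (DMSO/toluene, 70 °C) gives 8 without relying on the enol-silane interception.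

Step 5. The facial selectivity of the hydride addition is predicted, not demonstrated. The fallback sets out from 8 and returns at 10. If reduction gives mainly the C2 epimer, the cyclic 1,6-O-phenylboronate of [(1R,2S,5R,6S)-5-(benzoyloxy)-1,2,6-trihydroxycyclohex-3-en-1-yl]methyl benzoate F2, it is not discarded. A Mitsunobu reaction with benzoic acid (PPh3, DIAD, THF, 0 °C) inverts C2 and installs the benzoate in one operation to give 10. Compound 10 is then deboronated as in the second half of step 6.

Step 3. The enone is electron-poor and hindered, and the amine formed from NMO could trigger loss of the β-benzoate. The fallback sets out from 4 and returns at 5. An acidic Ru-catalysed flash dihydroxylation (RuCl3 cat., NaIO4, CeCl3 cat., EtOAc/MeCN/H2O, 0 °C) suits electron-poor alkenes and excludes base. It gives, from the same face, the free diol (2S,3S,4R)-4-(benzoyloxy)-2-[(benzoyloxy)methyl]-2,3-dihydroxycyclopentan-1-one F3. Condensation of F3 with PhB(OH)2 (MgSO4, CH2Cl2, rt) then gives 5.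

**Further compounds**
F1 | step 4 | cyclic phenylboronate of (4R,5S,6S)-4-(benzoyloxy)-6-[(benzoyloxy)methyl]-5,6-dihydroxycyclohexan-1-one | O=C1CC[C@@H](OC(=O)c2ccccc2)[C@@H]2OB(c3ccccc3)O[C@]12COC(=O)c1ccccc1
F2 | step 5 | cyclic 1,6-O-phenylboronate of [(1R,2S,5R,6S)-5-(benzoyloxy)-1,2,6-trihydroxycyclohex-3-en-1-yl]methyl benzoate | O[C@H]1C=C[C@@H](OC(=O)c2ccccc2)[C@@H]2OB(c3ccccc3)O[C@]12COC(=O)c1ccccc1
F3 | step 3 | (2S,3S,4R)-4-(benzoyloxy)-2-[(benzoyloxy)methyl]-2,3-dihydroxycyclopentan-1-one | O=C1C[C@@H](OC(=O)c2ccccc2)[C@H](O)[C@@]1(O)COC(=O)c1ccccc1
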